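**Retrosynthetic overview**
- The target comes from its tetra-MOM ether by acetal cleavage. Ring C is closed last, at C4–C4a, by Friedel–Crafts cycloacylation of an (E)-3-aryl-3-aryloxy-2-(methoxymethoxy)acrylic acid.
- Feature used: in ring A the ring oxygen O1 sits on C8a, whose two ortho carbons are C8 (blocked by the 1,1-dimethylallyl group) and C4a (free, para to O7 and ortho to O5). The acyl carbon C4 can therefore close ring C only at C4a.
- The acid comes from forming the O1–C2 bond by addition–elimination of the ring A phenol on a β-chloroacrylate. The C2–C3 bond comes from a glycolate aldol on the ring B aldehyde, followed by oxidation and deoxychlorination.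
- The ring A phenol comes from an aromatic Claisen rearrangement of the symmetric prenyl ether of bis-MOM phloroglucinol. The ring B aldehyde comes from vanillin by propargyl-Claisen chromene annulation, hydrogenation, C5 bromination, methyl-to-MOM exchange and Stille prenylation.
- Ring order: rings A and B are bought as arenes; the dimethylpyran ring on ring B is formed in step 5 and saturated in step 6; ring C is formed in step 17.

Key step: step 17

Assumption: the tetrasubstituted acrylate alkenes made from step 14 onward may form as E/Z mixtures, the isomer drawn being the one that closes and the other being expected to converge on it at the acylium stage of step 17; the aldol product is carried on as a racemic diastereomer mixture because both of its stereocentres disappear in steps 13 and 14.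

**Route**

Step 1
Reactants: 1 phloroglucinol
Product: 2 3,5-bis(methoxymethoxy)phenol
Conditions: MOMCl (2 equiv), i-Pr2NEt, DMF, 0 °C to rt; chromatography (mono- and tris-ethers recycled)
Reagents that add atoms: chloromethyl methyl ether (MOMCl), COCCl
Why: O-alkylation of the C3-symmetric triphenol with two equivalents of MOMCl (Williamson-type acetal formation) should give the bis-ether as the main, separable component of a statistical mixture, and all positions are equivalent so no regiochemical question arises.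

Step 2
Reactants: 2 3,5-bis(methoxymethoxy)phenol; 3 prenyl bromide
Product: 4 1,3-bis(methoxymethoxy)-5-[(3-methylbut-2-en-1-yl)oxy]benzene
Conditions: K2CO3, acetone, reflux
Reagents that add atoms: none
Why: Williamson etherification of the single free phenol, where the weak carbonate base in acetone should favour O- over C-prenylation.

Step 3
Reactants: 4 1,3-bis(methoxymethoxy)-5-[(3-methylbut-2-en-1-yl)oxy]benzene
Product: 5 3,5-bis(methoxymethoxy)-2-(2-methylbut-3-en-2-yl)phenol
Conditions: PhNEt2, 190 °C, sealed tube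
Reagents that add atoms: none
Why: Aromatic Claisen rearrangement ([3,3]) delivers the allyl unit inverted, as the 1,1-dimethylallyl group, to an ortho carbon; both ortho carbons are equivalent by symmetry, and the basic amine solvent should suppress acid-induced cyclisation of the new phenol onto its own alkene.

Step 4
Reactants: 6 vanillin; 7 3-chloro-3-methylbut-1-yne
Product: 8 3-methoxy-4-[(2-methylbut-3-yn-2-yl)oxy]benzaldehyde
Conditions: K2CO3, KI (cat.), CuI (cat.), acetone, reflux
Reagents that add atoms: none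
Why: Copper-assisted O-alkylation of the phenoxide with the tertiary propargylic chloride is the standard entry to aryl 1,1-dimethylpropargyl ethers.

Step 5
Reactants: 8 3-methoxy-4-[(2-methylbut-3-yn-2-yl)oxy]benzaldehyde
Product: 9 8-methoxy-2,2-dimethyl-2H-chromene-6-carbaldehyde
Conditions: PhNEt2, 190 °C
Reagents that add atoms: none
Why: Propargyl Claisen rearrangement to the only free ortho carbon (the other carries the methoxy group), then 1,5-hydrogen shift and oxa-6π electrocyclisation, should give the 2,2-dimethylchromene in one thermal operation.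

Step 6
Reactants: 9 8-methoxy-2,2-dimethyl-2H-chromene-6-carbaldehyde
Product: 10 8-methoxy-2,2-dimethylchromane-6-carbaldehyde
Conditions: H2 (1 atm), Pd/C, Ph2S (cat.), EtOAc, rt
Reagents that add atoms: none
Why: Catalytic hydrogenation over sulfide-moderated Pd/C should saturate the cis-disubstituted styrenyl alkene while leaving the aryl aldehyde untouched.

Step 7
Reactants: 10 8-methoxy-2,2-dimethylchromane-6-carbaldehyde
Product: 11 5-bromo-8-methoxy-2,2-dimethylchromane-6-carbaldehyde
Conditions: Br2, NaOAc, AcOH, rt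
Reagents that add atoms: bromine, BrBr
Why: Electrophilic aromatic bromination should go to C5, which is para to the 8-methoxy group and ortho to the ring alkyl carbon (the same preference that sends veratraldehyde to its 6-bromo derivative), whereas C7 is only ortho to the methoxy group.

Step 8
Reactants: 11 5-bromo-8-methoxy-2,2-dimethylchromane-6-carbaldehyde
Product: 13 5-bromo-8-hydroxy-2,2-dimethylchromane-6-carbaldehyde, via aryloxydibromoborane 12 (not isolated)
Conditions: BBr3, CH2Cl2, −78 to 0 °C; then H2O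
Reagents that add atoms: none
Why: Lewis-acid ether cleavage in which bromide attacks the methyl group of the chelated guaiacol-type ether by SN2, while the tertiary ring ether is not open to SN2 and would re-close if it ionised.

Step 9
Reactants: 13 5-bromo-8-hydroxy-2,2-dimethylchromane-6-carbaldehyde
Product: 14 5-bromo-8-(methoxymethoxy)-2,2-dimethylchromane-6-carbaldehyde
Conditions: MOMCl, i-Pr2NEt, CH2Cl2, 0 °C to rt
Reagents that add atoms: chloromethyl methyl ether (MOMCl), COCCl
Why: Standard MOM protection of a phenol, giving the acid-labile group that can be removed at the end without touching the alkenes.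

Step 10
Reactants: 14 5-bromo-8-(methoxymethoxy)-2,2-dimethylchromane-6-carbaldehyde; 15 tributyl(3-methylbut-2-en-1-yl)stannane
Product: 16 8-(methoxymethoxy)-2,2-dimethyl-5-(3-methylbut-2-en-1-yl)chromane-6-carbaldehyde
Conditions: Pd(PPh3)4 (cat.), DMF, 90 °C
Reagents that add atoms: none
Why: Stille coupling in which the ortho formyl group speeds oxidative addition and the allyl unit should be transferred at its primary terminus (linear prenyl), since bond formation at the tertiary terminus next to a doubly ortho-substituted arene is disfavoured.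

Step 11
Reactants: 17 methyl glycolate
Product: 18 methyl 2-(methoxymethoxy)acetate
Conditions: MOMCl, i-Pr2NEt, CH2Cl2, 0 °C to rt
Reagents that add atoms: chloromethyl methyl ether (MOMCl), COCCl
Why: Standard MOM protection of a primary alcohol, placing the future C3 oxygen in protected form.

Step 12
Reactants: 16 8-(methoxymethoxy)-2,2-dimethyl-5-(3-methylbut-2-en-1-yl)chromane-6-carbaldehyde; 18 methyl 2-(methoxymethoxy)acetate
Product: 21 methyl 3-hydroxy-2-(methoxymethoxy)-3-[8-(methoxymethoxy)-2,2-dimethyl-5-(3-methylbut-2-en-1-yl)chroman-6-yl]propanoate (racemic syn/anti mixture), via glycolate lithium enolate 19 (not isolated), via lithium aldolate 20 (not isolated)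
Conditions: LDA, THF, −78 °C; then 16, −78 °C; AcOH quench
Reagents that add atoms: none
Why: Aldol addition of a preformed α-alkoxy ester enolate to a non-enolisable aryl aldehyde forms the C2–C3 bond, and the two new stereocentres need no control because they are removed in steps 13 and 14.

Step 13
Reactants: 21 methyl 3-hydroxy-2-(methoxymethoxy)-3-[8-(methoxymethoxy)-2,2-dimethyl-5-(3-methylbut-2-en-1-yl)chroman-6-yl]propanoate
Product: 22 methyl 2-(methoxymethoxy)-3-oxo-3-[8-(methoxymethoxy)-2,2-dimethyl-5-(3-methylbut-2-en-1-yl)chroman-6-yl]propanoate (racemic)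
Conditions: IBX, DMSO, rt
Reagents that add atoms: none
Why: Hypervalent-iodine oxidation of the benzylic β-hydroxy ester gives the β-keto ester under neutral conditions that spare the MOM acetals and the prenyl alkene.

Step 14
Reactants: 22 methyl 2-(methoxymethoxy)-3-oxo-3-[8-(methoxymethoxy)-2,2-dimethyl-5-(3-methylbut-2-en-1-yl)chroman-6-yl]propanoate
Product: 23 methyl (E)-3-chloro-2-(methoxymethoxy)-3-[8-(methoxymethoxy)-2,2-dimethyl-5-(3-methylbut-2-en-1-yl)chroman-6-yl]prop-2-enoate
Conditions: Ph3PCl2, Et3N, MeCN, 0 to 60 °C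
Reagents that add atoms: dichlorotriphenylphosphorane, ClP(Cl)(c1ccccc1)(c1ccccc1)c1ccccc1
Why: Appel-type deoxychlorination of a β-dicarbonyl enol, in which the enolate oxygen is captured as an oxyphosphonium ion and chloride replaces it by conjugate addition–elimination, the amine buffer keeping the medium non-acidic for the MOM groups.

Step 15
Reactants: 23 methyl (E)-3-chloro-2-(methoxymethoxy)-3-[8-(methoxymethoxy)-2,2-dimethyl-5-(3-methylbut-2-en-1-yl)chroman-6-yl]prop-2-enoate; 5 3,5-bis(methoxymethoxy)-2-(2-methylbut-3-en-2-yl)phenol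
Product: 24 methyl (E)-3-[3,5-bis(methoxymethoxy)-2-(2-methylbut-3-en-2-yl)phenoxy]-2-(methoxymethoxy)-3-[8-(methoxymethoxy)-2,2-dimethyl-5-(3-methylbut-2-en-1-yl)chroman-6-yl]prop-2-enoate
Conditions: Cs2CO3, DMF, 60 °C
Reagents that add atoms: none
Why: Nucleophilic vinylic substitution (addition–elimination) of the caesium phenoxide at the ester-activated β-carbon forms the O1–C2 bond, as in the known preparation of β-aryloxycinnamates from β-chlorocinnamates.

Step 16
Reactants: 24 methyl (E)-3-[3,5-bis(methoxymethoxy)-2-(2-methylbut-3-en-2-yl)phenoxy]-2-(methoxymethoxy)-3-[8-(methoxymethoxy)-2,2-dimethyl-5-(3-methylbut-2-en-1-yl)chroman-6-yl]prop-2-enoate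
Product: 26 (E)-3-[3,5-bis(methoxymethoxy)-2-(2-methylbut-3-en-2-yl)phenoxy]-2-(methoxymethoxy)-3-[8-(methoxymethoxy)-2,2-dimethyl-5-(3-methylbut-2-en-1-yl)chroman-6-yl]prop-2-enoic acid, via lithium carboxylate 25 (not isolated)
Conditions: LiOH, THF/MeOH/H2O, 40 °C; then AcOH to pH 5, 0 °C
Reagents that add atoms: lithium hydroxide, [Li+].[OH-]
Why: Ester saponification by acyl–oxygen cleavage, with the β-carbon shielded from hydroxide by its four substituents and the α-alkoxy group, and a weak-acid work-up that the MOM acetals tolerate.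

Step 17
Reactants: 26 (E)-3-[3,5-bis(methoxymethoxy)-2-(2-methylbut-3-en-2-yl)phenoxy]-2-(methoxymethoxy)-3-[8-(methoxymethoxy)-2,2-dimethyl-5-(3-methylbut-2-en-1-yl)chroman-6-yl]prop-2-enoic acid
Product: 28 3,5,7-tris(methoxymethoxy)-2-[8-(methoxymethoxy)-2,2-dimethyl-5-(3-methylbut-2-en-1-yl)chroman-6-yl]-8-(2-methylbut-3-en-2-yl)-4H-chromen-4-one, via acid chloride 27 (not isolated)
Conditions: 1-chloro-N,N,2-trimethylprop-1-en-1-amine (1.0 equiv), CH2Cl2, 0 °C; then AgOTf, 2,6-di-tert-butyl-4-methylpyridine, −40 °C to rt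
Reagents that add atoms: none
Why: The α-chloroenamine converts the acid into acid chloride 27 without releasing acid (the only by-product is an amide), AgOTf then abstracts chloride to give an acyl triflate or acylium ion that attacks C4a of ring A in an intramolecular Friedel–Crafts acylation, and the hindered pyridine takes up the proton to leave the 4-pyranone. The closest known reaction type is the cycloacylation of β-aryloxycinnamic acids and their acid chlorides to flavones and chromones, here with an extra 2-alkoxy group on the alkene. Ring C closes as a six-membered ring through O1 and the C2=C3 alkene, formally a 6-exo-trig attack of C4a on the acyl carbon with the carbonyl oxygen left outside the ring. No stereocentre is formed. The step needs site selectivity and a suitable alkene geometry: C8 carries the 1,1-dimethylallyl group, so C4a (para to the 7-oxygen, ortho to the 5-oxygen) is the only carbon ortho to O1 that can be acylated, and the acylium ion is in resonance with an oxocarbenium–ketene form in which C2–C3 is a single bond, so either alkene isomer can rotate into the closing geometry while the much less nucleophilic C6' of ring B, which would give an indenone, should not compete. Holding the chloroenamine to one equivalent avoids a keteniminium ion that could add to the two alkenes, and the buffered, water-free medium should preserve the four MOM acetals, the prenyl group and the 1,1-dimethylallyl group.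

Step 18
Reactants: 28 3,5,7-tris(methoxymethoxy)-2-[8-(methoxymethoxy)-2,2-dimethyl-5-(3-methylbut-2-en-1-yl)chroman-6-yl]-8-(2-methylbut-3-en-2-yl)-4H-chromen-4-one
Product: 29 Broussoflavonol E
Conditions: HCl (2 M aq), MeOH/THF, 40 °C
Reagents that add atoms: none
Why: Acid-catalysed transacetalisation to dimethoxymethane removes all four MOM groups under conditions mild enough for the alkenes, since the 2'-prenyl group has no neighbouring hydroxyl to trap a cation and the vinyl group at C8 would have to form a secondary cation.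

**Compound list**

1 | phloroglucinol | Oc1cc(O)cc(O)c1 | starting material
2 | 3,5-bis(methoxymethoxy)phenol | COCOc1cc(O)cc(OCOC)c1 | intermediate
3 | prenyl bromide (1-bromo-3-methylbut-2-ene) | CC(C)=CCBr | starting material
4 | 1,3-bis(methoxymethoxy)-5-[(3-methylbut-2-en-1-yl)oxy]benzene | COCOc1cc(OCC=C(C)C)cc(OCOC)c1 | intermediate
5 | 3,5-bis(methoxymethoxy)-2-(2-methylbut-3-en-2-yl)phenol | C=CC(C)(C)c1c(O)cc(OCOC)cc1OCOC | intermediate
6 | vanillin | COc1cc(C=O)ccc1O | starting material
7 | 3-chloro-3-methylbut-1-yne | C#CC(C)(C)Cl | starting material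
8 | 3-methoxy-4-[(2-methylbut-3-yn-2-yl)oxy]benzaldehyde | COc1cc(C=O)ccc1OC(C)(C)C#C | intermediate
9 | 8-methoxy-2,2-dimethyl-2H-chromene-6-carbaldehyde | COc1cc(C=O)cc2C=CC(C)(C)Oc12 | intermediate
10 | 8-methoxy-2,2-dimethylchromane-6-carbaldehyde | COc1cc(C=O)cc2CCC(C)(C)Oc12 | intermediate
11 | 5-bromo-8-methoxy-2,2-dimethylchromane-6-carbaldehyde | COc1cc(C=O)c(Br)c2CCC(C)(C)Oc12 | intermediate
12 | dibromo[(5-bromo-6-formyl-2,2-dimethylchroman-8-yl)oxy]borane | BrB(Br)Oc1cc(C=O)c(Br)c2CCC(C)(C)Oc12 | intermediate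
13 | 5-bromo-8-hydroxy-2,2-dimethylchromane-6-carbaldehyde | Oc1cc(C=O)c(Br)c2CCC(C)(C)Oc12 | intermediate
14 | 5-bromo-8-(methoxymethoxy)-2,2-dimethylchromane-6-carbaldehyde | COCOc1cc(C=O)c(Br)c2CCC(C)(C)Oc12 | intermediate
15 | tributyl(3-methylbut-2-en-1-yl)stannane | CCCC[Sn](CCCC)(CCCC)CC=C(C)C | starting material
16 | 8-(methoxymethoxy)-2,2-dimethyl-5-(3-methylbut-2-en-1-yl)chromane-6-carbaldehyde | COCOc1cc(C=O)c(CC=C(C)C)c2CCC(C)(C)Oc12 | intermediate
17 | methyl glycolate | OCC(=O)OC | starting material
18 | methyl 2-(methoxymethoxy)acetate | COCOCC(=O)OC | intermediate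
19 | lithium enolate of 18 (lithium 1-methoxy-2-(methoxymethoxy)ethen-1-olate) | [Li+].COCOC=C([O-])OC | intermediate
20 | lithium aldolate of 21 (racemic diastereomer mixture) | [Li+].COC(=O)C(OCOC)C([O-])c1cc(OCOC)c2OC(C)(C)CCc2c1CC=C(C)C | intermediate
21 | methyl 3-hydroxy-2-(methoxymethoxy)-3-[8-(methoxymethoxy)-2,2-dimethyl-5-(3-methylbut-2-en-1-yl)chroman-6-yl]propanoate (racemic syn/anti mixture) | COC(=O)C(OCOC)C(O)c1cc(OCOC)c2OC(C)(C)CCc2c1CC=C(C)C | intermediate
22 | methyl 2-(methoxymethoxy)-3-oxo-3-[8-(methoxymethoxy)-2,2-dimethyl-5-(3-methylbut-2-en-1-yl)chroman-6-yl]propanoate (racemic) | COC(=O)C(OCOC)C(=O)c1cc(OCOC)c2OC(C)(C)CCc2c1CC=C(C)C | intermediate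
23 | methyl (E)-3-chloro-2-(methoxymethoxy)-3-[8-(methoxymethoxy)-2,2-dimethyl-5-(3-methylbut-2-en-1-yl)chroman-6-yl]prop-2-enoate (chlorine cis to the ester) | COC(=O)/C(OCOC)=C(\Cl)c1cc(OCOC)c2OC(C)(C)CCc2c1CC=C(C)C | intermediate
24 | methyl (E)-3-[3,5-bis(methoxymethoxy)-2-(2-methylbut-3-en-2-yl)phenoxy]-2-(methoxymethoxy)-3-[8-(methoxymethoxy)-2,2-dimethyl-5-(3-methylbut-2-en-1-yl)chroman-6-yl]prop-2-enoate (aryloxy cis to the ester) | COC(=O)/C(OCOC)=C(\Oc1cc(OCOC)cc(OCOC)c1C(C)(C)C=C)c1cc(OCOC)c2OC(C)(C)CCc2c1CC=C(C)C | intermediate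
25 | lithium salt of acid 26 | [Li+].[O-]C(=O)/C(OCOC)=C(\Oc1cc(OCOC)cc(OCOC)c1C(C)(C)C=C)c1cc(OCOC)c2OC(C)(C)CCc2c1CC=C(C)C | intermediate
26 | (E)-3-[3,5-bis(methoxymethoxy)-2-(2-methylbut-3-en-2-yl)phenoxy]-2-(methoxymethoxy)-3-[8-(methoxymethoxy)-2,2-dimethyl-5-(3-methylbut-2-en-1-yl)chroman-6-yl]prop-2-enoic acid (carboxyl cis to the ring A aryloxy group) | OC(=O)/C(OCOC)=C(\Oc1cc(OCOC)cc(OCOC)c1C(C)(C)C=C)c1cc(OCOC)c2OC(C)(C)CCc2c1CC=C(C)C | intermediate
27 | acid chloride of 26 | ClC(=O)/C(OCOC)=C(\Oc1cc(OCOC)cc(OCOC)c1C(C)(C)C=C)c1cc(OCOC)c2OC(C)(C)CCc2c1CC=C(C)C | intermediate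
28 | 3,5,7-tris(methoxymethoxy)-2-[8-(methoxymethoxy)-2,2-dimethyl-5-(3-methylbut-2-en-1-yl)chroman-6-yl]-8-(2-methylbut-3-en-2-yl)-4H-chromen-4-one (3,5,7,3'-tetrakis-O-MOM Broussoflavonol E) | C=CC(C)(C)c1c(OCOC)cc(OCOC)c2c(=O)c(OCOC)c(-c3cc(OCOC)c4c(c3CC=C(C)C)CCC(C)(C)O4)oc12 | intermediate
29 | Broussoflavonol E (3,5,7-trihydroxy-2-[8-hydroxy-2,2-dimethyl-5-(3-methylbut-2-en-1-yl)chroman-6-yl]-8-(2-methylbut-3-en-2-yl)-4H-chromen-4-one; no stereocentres) | C=CC(C)(C)c1c(O)cc(O)c2c(=O)c(O)c(-c3cc(O)c4c(c3CC=C(C)C)CCC(C)(C)O4)oc12 | target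

**Step count**

Total: 18 steps. Longest linear sequence: 14 steps (vanillin 6 to 29, steps 4–10 and 12–18).

**Steps most likely to fail**

Step 17 (key step).
- What may go wrong: the activated acyl carbon may be captured by the methoxy oxygen of the neighbouring C3 MOM acetal (a five-membered acyloxonium ion, so the acyl donor is lost). MOM groups may also be lost to traces of acid, or closure may be too slow for steric reasons.
- Fallback: it sets out from 5 and 16 and comes back at 28, closing ring C at O1–C2 by known chalcone chemistry. Phenol 5 is ortho-formylated at its only free ortho carbon ((CH2O)n, MgCl2, Et3N, MeCN, reflux) to 2-hydroxy-4,6-bis(methoxymethoxy)-3-(2-methylbut-3-en-2-yl)benzaldehyde F1. MeMgBr gives the carbinol 1-[2-hydroxy-4,6-bis(methoxymethoxy)-3-(2-methylbut-3-en-2-yl)phenyl]ethanol F2, and MnO2 oxidises it to the acetophenone 1-[2-hydroxy-4,6-bis(methoxymethoxy)-3-(2-methylbut-3-en-2-yl)phenyl]ethanone F3. Claisen–Schmidt condensation of F3 with aldehyde 16 (KOH, EtOH) gives the 2'-hydroxychalcone F4. Algar–Flynn–Oyamada oxidation (H2O2, NaOH, MeOH) should give the 3-hydroxyflavone 5,7,3'-tris-O-MOM Broussoflavonol E F5, and MOMCl/i-Pr2NEt returns it to 28. Aurone formation is the known weakness of this oxidation with a 6'-alkoxy chalcone.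

Step 15.
- What may go wrong: addition of the ortho-tert-alkyl phenoxide to the tetrasubstituted β-carbon, which is flanked by the ortho-prenyl arene, may be slower than attack at the ester carbonyl or base-induced breakdown of 23.
- Fallback: it sets out from 16 and 5 and comes back at 24, moving the C–O bond formation to a secondary benzylic carbon. Darzens condensation of 16 with methyl dichloroacetate (NaOMe, Et2O, 0 °C) gives the chloroglycidate methyl 2-chloro-3-[8-(methoxymethoxy)-2,2-dimethyl-5-(3-methylbut-2-en-1-yl)chroman-6-yl]oxirane-2-carboxylate F6. On warming this should isomerise to the chloro oxo ester methyl 3-chloro-2-oxo-3-[8-(methoxymethoxy)-2,2-dimethyl-5-(3-methylbut-2-en-1-yl)chroman-6-yl]propanoate F7. The phenoxide of 5 (K2CO3, acetone) displaces the benzylic chloride to give the aryloxy oxo ester methyl 3-[3,5-bis(methoxymethoxy)-2-(2-methylbut-3-en-2-yl)phenoxy]-2-oxo-3-[8-(methoxymethoxy)-2,2-dimethyl-5-(3-methylbut-2-en-1-yl)chroman-6-yl]propanoate F8. Enolisation and O-alkylation with MOMCl (i-Pr2NEt, CH2Cl2) should then give the enol ether 24.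

Step 14.
- What may go wrong: chloride addition–elimination at the hindered oxyphosphonium enol may be sluggish, so the keto ester returns on work-up, or the acetal next to the activated enol may be lost.
- Fallback: it sets out from 22 and 5 and comes back at 24, replacing the chloride by a sulfonate and the substitution by a cross-coupling. Keto ester 22 is converted (KHMDS, PhNTf2, THF, −78 °C) into the enol triflate methyl (E)-2-(methoxymethoxy)-3-[8-(methoxymethoxy)-2,2-dimethyl-5-(3-methylbut-2-en-1-yl)chroman-6-yl]-3-(trifluoromethylsulfonyloxy)prop-2-enoate F9. Palladium-catalysed C–O coupling of F9 with phenol 5 (Pd2(dba)3, a bulky biaryl di-tert-butylphosphine, K3PO4, toluene, 80 °C) should give 24 directly.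

**Further compounds**

F1 | step 17 | 2-hydroxy-4,6-bis(methoxymethoxy)-3-(2-methylbut-3-en-2-yl)benzaldehyde | O=Cc1c(O)c(C(C)(C)C=C)c(OCOC)cc1OCOC
F2 | step 17 | 1-[2-hydroxy-4,6-bis(methoxymethoxy)-3-(2-methylbut-3-en-2-yl)phenyl]ethanol (racemic) | CC(O)c1c(O)c(C(C)(C)C=C)c(OCOC)cc1OCOC
F3 | step 17 | 1-[2-hydroxy-4,6-bis(methoxymethoxy)-3-(2-methylbut-3-en-2-yl)phenyl]ethanone | CC(=O)c1c(O)c(C(C)(C)C=C)c(OCOC)cc1OCOC
F4 | step 17 | (E)-1-[2-hydroxy-4,6-bis(methoxymethoxy)-3-(2-methylbut-3-en-2-yl)phenyl]-3-[8-(methoxymethoxy)-2,2-dimethyl-5-(3-methylbut-2-en-1-yl)chroman-6-yl]prop-2-en-1-one | O=C(/C=C/c1cc(OCOC)c2OC(C)(C)CCc2c1CC=C(C)C)c1c(O)c(C(C)(C)C=C)c(OCOC)cc1OCOC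
F5 | step 17 | 3-hydroxy-5,7-bis(methoxymethoxy)-2-[8-(methoxymethoxy)-2,2-dimethyl-5-(3-methylbut-2-en-1-yl)chroman-6-yl]-8-(2-methylbut-3-en-2-yl)-4H-chromen-4-one | C=CC(C)(C)c1c(OCOC)cc(OCOC)c2c(=O)c(O)c(-c3cc(OCOC)c4c(c3CC=C(C)C)CCC(C)(C)O4)oc12
F6 | step 15 | methyl 2-chloro-3-[8-(methoxymethoxy)-2,2-dimethyl-5-(3-methylbut-2-en-1-yl)chroman-6-yl]oxirane-2-carboxylate (racemic diastereomer mixture) | COC(=O)C1(Cl)OC1c1cc(OCOC)c2OC(C)(C)CCc2c1CC=C(C)C
F7 | step 15 | methyl 3-chloro-2-oxo-3-[8-(methoxymethoxy)-2,2-dimethyl-5-(3-methylbut-2-en-1-yl)chroman-6-yl]propanoate (racemic) | COC(=O)C(=O)C(Cl)c1cc(OCOC)c2OC(C)(C)CCc2c1CC=C(C)C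
F8 | step 15 | methyl 3-[3,5-bis(methoxymethoxy)-2-(2-methylbut-3-en-2-yl)phenoxy]-2-oxo-3-[8-(methoxymethoxy)-2,2-dimethyl-5-(3-methylbut-2-en-1-yl)chroman-6-yl]propanoate (racemic) | COC(=O)C(=O)C(Oc1cc(OCOC)cc(OCOC)c1C(C)(C)C=C)c1cc(OCOC)c2OC(C)(C)CCc2c1CC=C(C)C
F9 | step 14 | methyl (E)-2-(methoxymethoxy)-3-[8-(methoxymethoxy)-2,2-dimethyl-5-(3-methylbut-2-en-1-yl)chroman-6-yl]-3-(trifluoromethylsulfonyloxy)prop-2-enoate | COC(=O)/C(OCOC)=C(\OS(=O)(=O)C(F)(F)F)c1cc(OCOC)c2OC(C)(C)CCc2c1CC=C(C)C
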